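**Retrosynthetic overview**

1. Ring A numbering: C1 = ketone carbon, C2 = alkene carbon carrying C7H2–O, C3 = alkene CH, C4 = CH–O-tigloyl, C5 = CH–isopropyl, C6 = CH–OAc. Target ⇐ C6–H acetoxylation (trans to isopropyl) of bis-tiglate enone 14 ⇐ double Mitsunobu esterification (both tiglates, inversion at C4) of trans-diol enone 12.
2. 12 ⇐ opening of a β,γ-epoxy ketone (C2=C3 and C4–OH appear together) ⇐ excision of one carbon at C1 (C1–CO2R → C1=O) from cis-fused lactone 7 after α-hydroxylation and anti-epoxidation.
3. 7 ⇐ enantioselective, metal-templated Diels–Alder reaction that forms C1–C2 and C5–C6 at once: diene C2–C5 with C7–OH = dienol 4, dienophile C6=C1–CO2Me = methyl acrylate; 4 ⇐ isobutyraldehyde + a four-carbon phosphonate.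
4. Ring order: ring A and the temporary lactone ring B together in the key step, then a temporary oxirane (ring C); rings B and C are opened again and only ring A stays.
5. Enabling feature: the exocyclic oxygen on C7 sits on C2 next to the ketone carbon C1 (O–C7–C2–C1). The C7 alkoxide of the diene and an ester carbonyl on the future C1 can therefore be clamped on one chiral metal template, which fixes which ends join and which diene face reacts. The one stereocenter set there that survives (C5) relays C4 and C6.

Key step: step 3

Assumption: the template made from (S)-BINOL is taken to give the (3aR,6S,7aS)-lactone 7; if the sense of induction is the opposite, (R)-BINOL is used and nothing else changes.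

**Route**

Step 1
Reactants: 1 isobutyraldehyde (2-methylpropanal); 2 triethyl (E)-4-phosphonocrotonate
Product: 3 ethyl (2E,4E)-6-methylhepta-2,4-dienoate
Conditions: LiN(SiMe3)2, THF, −78 °C → 0 °C
Reagents that add atoms: none
Why: A vinylogous Horner–Wadsworth–Emmons olefination of an unhindered aldehyde with the stabilized allylic phosphonate anion should give the (E,E)-dienoate, and a minor (4Z) isomer can be equilibrated with catalytic iodine or left behind in step 3.

Step 2
Reactants: 3 ethyl (2E,4E)-6-methylhepta-2,4-dienoate
Product: 4 (2E,4E)-6-methylhepta-2,4-dien-1-ol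
Conditions: i-Bu2AlH (2.2 equiv), CH2Cl2, −78 °C; aq. potassium sodium tartrate
Reagents that add atoms: none
Why: 1,2-Reduction of a conjugated ester with i-Bu2AlH (DIBAL-H reduction) gives the allylic alcohol and leaves the diene untouched.

Step 3
Reactants: 4 (2E,4E)-6-methylhepta-2,4-dien-1-ol; 5 methyl acrylate
Product: 7 (3aR,6S,7aS)-6-(propan-2-yl)-3a,6,7,7a-tetrahydro-2-benzofuran-1(3H)-one (cis-fused lactone), via hydroxy ester cycloadduct 6 (not isolated)
Conditions: MeMgBr (1.0 equiv), Me2Zn (1.0 equiv), (S)-BINOL (0.2 equiv), 5 (3 equiv), CH2Cl2, 0 °C → rt; then H2O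
Reagents that add atoms: none
Why: The bromomagnesium alkoxide of 4 and the carbonyl oxygen of 5 are held on one BINOL-bridged zinc/magnesium Lewis acid, so a concerted, LUMO-lowered [4π+2π] cycloaddition inside this assembly forms C1–C2 and C5–C6 together. The closest known reaction type is the Lewis-acid-templated, hydroxyl-directed enantioselective Diels–Alder reaction of 2,4-dienols with methyl acrylate, which likewise ends in a cis-fused lactone. Ring A closes by suprafacial–suprafacial [4+2] cycloaddition, and ring B by 5-exo-trig transesterification of the C7 alkoxide onto the neighbouring cis ester of 6 with loss of methoxide. C2 and C5 become cis because both diene double bonds are E, their absolute configuration comes from the BINOL ligand that blocks one diene face, and C1 (ester cis to C7, endo within the template) is a transient center erased in step 7. The step needs regioselectivity (ester carbon next to C2, not C5) and facial selectivity; the first is secured by the C7–O–metal–O=C clamp that the allylic hydroxyl of 4 makes possible, the second by the chiral template, and only the (E,E)-diene can reach the s-cis geometry.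

Step 4
Reactants: 7 cis-fused lactone
Product: 8 (3aS,6S,7aR)-7a-hydroxy-6-(propan-2-yl)-3a,6,7,7a-tetrahydro-2-benzofuran-1(3H)-one
Conditions: KN(SiMe3)2, THF, −78 °C; 2-(phenylsulfonyl)-3-phenyloxaziridine, −78 °C; AcOH
Reagents that add atoms: 2-(phenylsulfonyl)-3-phenyloxaziridine, O=S(=O)(c1ccccc1)N1OC1c1ccccc1
Why: Enolate hydroxylation with an N-sulfonyloxaziridine (Davis oxidation) should attack the lactone enolate on the convex face and keep the ring fusion cis; the new carbinol center at C1 only prepares the later carbon excision and is destroyed in step 7.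

Step 5
Reactants: 8 α-hydroxy lactone
Product: 9 epoxy hydroxy lactone (8 with C3=C4 of ring A turned into an oxirane; oxirane oxygen trans to the isopropyl group and to the lactone CH2O, cis to the tertiary OH)
Conditions: mCPBA, NaHCO3, CH2Cl2, 0 °C → rt
Reagents that add atoms: mCPBA, OOC(=O)c1cccc(Cl)c1
Why: In this Prilezhaev epoxidation the peracid should approach the alkene anti to the two cis allylic substituents at C2 and C5 (and syn to the hydrogen-bonding tertiary hydroxyl), which sets both oxirane centers and thereby the later C4 configuration.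

Step 6
Reactants: 9 epoxy hydroxy lactone
Product: 10 epoxy triol (1,2-bis(hydroxymethyl)-5-isopropyl-3,4-epoxycyclohexan-1-ol; both CH2OH groups and the isopropyl group on one face, oxirane oxygen and tertiary OH on the other)
Conditions: LiBH4, THF, 0 °C → rt; then H2O
Reagents that add atoms: none
Why: Borohydride reduction of an α-hydroxy lactone to the diol is fast, whereas a 1,2-disubstituted oxirane is inert to LiBH4 at this temperature; no stereocenter is touched.

Step 7
Reactants: 10 epoxy triol
Product: 12 (4S,5S)-4-hydroxy-2-(hydroxymethyl)-5-(propan-2-yl)cyclohex-2-en-1-one, via epoxy ketone 11 (not isolated)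
Conditions: NaIO4, NaHCO3, THF/H2O, 0 °C → rt; then Et3N, CH2Cl2, rt
Reagents that add atoms: none
Why: Malaprade glycol cleavage removes the exocyclic carbon on C1 as formaldehyde and unveils the C1 ketone, and the resulting β,γ-epoxy ketone should open by base-mediated E1cB elimination to the γ-hydroxy enone, with the C4–O bond keeping the oxirane configuration (trans to isopropyl).

Step 8
Reactants: 12 trans-diol enone; 13 tiglic acid ((E)-2-methylbut-2-enoic acid)
Product: 14 [(3R,4S)-6-oxo-4-(propan-2-yl)-3-{[(E)-2-methylbut-2-enoyl]oxy}cyclohex-1-en-1-yl]methyl (E)-2-methylbut-2-enoate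
Conditions: 13 (2.6 equiv), PPh3, DIAD, THF, 0 °C → rt
Reagents that add atoms: none
Why: A double Mitsunobu esterification should acylate the primary allylic alcohol and, by SN2 inversion, the secondary allylic alcohol at C4, which places the C4 tiglate cis to the isopropyl group; E2 elimination is disfavoured because the C5 hydrogen is syn to the leaving group.

Step 9
Reactants: 14 bis-tiglate enone
Product: 15 target, [(3S,4S,5R)-5-acetoxy-6-oxo-4-(propan-2-yl)-3-{[(E)-2-methylbut-2-enoyl]oxy}cyclohex-1-en-1-yl]methyl (E)-2-methylbut-2-enoate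
Conditions: Mn(OAc)3·2H2O (3 equiv), benzene, reflux (Dean–Stark)
Reagents that add atoms: manganese triacetate Mn(OAc)3 (trivalent manganese), CC(=O)[O-].CC(=O)[O-].CC(=O)[O-].[Mn+3]
Why: α'-Acetoxylation of an enone through its manganese enolate should take place at C6, the only enolizable α' position, with acetate entering anti to the neighbouring isopropyl group; this trans epimer is also expected to be the more stable one, so a minor C6 epimer should converge on it by enolization.

**Compound list**

1 | isobutyraldehyde (2-methylpropanal) | CC(C)C=O | starting material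
2 | triethyl (E)-4-phosphonocrotonate (ethyl (E)-4-(diethoxyphosphoryl)but-2-enoate) | CCOC(=O)/C=C/CP(=O)(OCC)OCC | starting material
3 | ethyl (2E,4E)-6-methylhepta-2,4-dienoate | CCOC(=O)/C=C/C=C/C(C)C | intermediate
4 | (2E,4E)-6-methylhepta-2,4-dien-1-ol | CC(C)/C=C/C=C/CO | intermediate
5 | methyl acrylate | COC(=O)C=C | starting material
6 | methyl (1S,2R,5S)-2-(hydroxymethyl)-5-(propan-2-yl)cyclohex-3-ene-1-carboxylate (formed as its metal alkoxide) | OC[C@@H]1C=C[C@H](C(C)C)C[C@@H]1C(=O)OC | intermediate
7 | (3aR,6S,7aS)-6-(propan-2-yl)-3a,6,7,7a-tetrahydro-2-benzofuran-1(3H)-one (cis-fused; isopropyl cis to the lactone ring) | O=C1OC[C@@H]2C=C[C@H](C(C)C)C[C@H]12 | intermediate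
8 | (3aS,6S,7aR)-7a-hydroxy-6-(propan-2-yl)-3a,6,7,7a-tetrahydro-2-benzofuran-1(3H)-one | O=C1OC[C@@H]2C=C[C@H](C(C)C)C[C@]12O | intermediate
9 | epoxy hydroxy lactone: 8 with an oxirane in place of the ring alkene, oxirane oxygen trans to isopropyl and lactone CH2O, cis to the tertiary OH | O=C1OC[C@@H]2[C@H]3O[C@H]3[C@H](C(C)C)C[C@]12O | intermediate
10 | epoxy triol: 1,2-bis(hydroxymethyl)-5-isopropyl-3,4-epoxycyclohexan-1-ol, CH2OH groups and isopropyl on one face, oxirane oxygen and tertiary OH on the other | OC[C@@H]1[C@H]2O[C@H]2[C@H](C(C)C)C[C@]1(O)CO | intermediate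
11 | epoxy ketone: 2-(hydroxymethyl)-5-isopropyl-3,4-epoxycyclohexan-1-one, CH2OH and isopropyl cis, oxirane oxygen trans to both | OC[C@@H]1[C@H]2O[C@H]2[C@H](C(C)C)CC1=O | intermediate
12 | (4S,5S)-4-hydroxy-2-(hydroxymethyl)-5-(propan-2-yl)cyclohex-2-en-1-one (4-OH trans to isopropyl) | OCC1=C[C@@H](O)[C@H](C(C)C)CC1=O | intermediate
13 | tiglic acid, (E)-2-methylbut-2-enoic acid | C/C=C(\C)C(O)=O | starting material
14 | [(3R,4S)-6-oxo-4-(propan-2-yl)-3-{[(E)-2-methylbut-2-enoyl]oxy}cyclohex-1-en-1-yl]methyl (E)-2-methylbut-2-enoate (ring tiglate cis to isopropyl) | C/C=C(\C)C(=O)OCC1=C[C@H](OC(=O)/C(C)=C/C)[C@H](C(C)C)CC1=O | intermediate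
15 | CNP0218511.1, [(3S,4S,5R)-5-acetoxy-6-oxo-4-(propan-2-yl)-3-{[(E)-2-methylbut-2-enoyl]oxy}cyclohex-1-en-1-yl]methyl (E)-2-methylbut-2-enoate | C/C=C(\C)C(=O)OCC1=C[C@H](OC(=O)/C(C)=C/C)[C@H](C(C)C)[C@@H](OC(C)=O)C1=O | target

**Totals**

Total step count: 9. Longest linear sequence: 9 steps (from 1 to 15).

**Steps most likely to fail and fallbacks**

Step 3. The templated cycloaddition may be sluggish or poorly face-selective, because the isopropyl-bearing diene terminus is bulkier than in the known cases. Incomplete assembly on the template would also let the untemplated pathway with the wrong regiochemistry compete. The fallback sets out from 4 and comes back at 7; it replaces the metal clamp by a covalent ester tether and takes the absolute configuration from a resolution. Acylation of 4 with acryloyl chloride (Et3N, CH2Cl2, 0 °C) gives (2E,4E)-6-methylhepta-2,4-dien-1-yl acrylate F1. A thermal intramolecular Diels–Alder reaction (toluene, 180 °C, BHT, sealed tube), followed by DBU equilibration of the ring fusion, should give the racemic cis-fused lactone F2. Aminolysis with (S)-1-phenylethylamine and AlMe3 gives two diastereomeric hydroxy amides, from which (1S,2R,5S)-2-(hydroxymethyl)-N-[(1S)-1-phenylethyl]-5-(propan-2-yl)cyclohex-3-ene-1-carboxamide F3 is separated by chromatography or crystallization. Acid-mediated relactonization of F3 (p-TsOH, toluene, reflux) returns 7.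

Step 8. Inversion at the hindered secondary allylic carbinol may be incomplete with the weakly acidic tiglic acid, and elimination or allylic transposition at the primary allylic alcohol may compete. The fallback sets out from 12 and comes back at 14; it separates the inversion from the tigloylation. Mitsunobu reaction with 4-nitrobenzoic acid (PPh3, DIAD, THF), the acid of choice for hindered alcohols, gives the C4-inverted bis(4-nitrobenzoate) F4. Mild methanolysis (K2CO3, MeOH, 0 °C) gives the cis-diol (4R,5S)-4-hydroxy-2-(hydroxymethyl)-5-(propan-2-yl)cyclohex-2-en-1-one F5. Conventional acylation with tigloyl chloride (pyridine, DMAP, CH2Cl2, 0 °C), which retains configuration, then gives 14.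

Step 9. Diastereocontrol at C6 may be poor, and radical side reactions at the allylic methyl groups of the tiglates or over-oxidation may occur under the hot oxidative conditions. The fallback sets out from 14 and comes back at 15; it uses ionic enolate chemistry instead. Kinetic α'-enolization with LiN(SiMe3)2 in the presence of Me3SiCl (THF, −78 °C) gives the cross-conjugated trimethylsilyl dienol ether F6 (C1–O–Si, C1=C6). Rubottom oxidation (mCPBA, NaHCO3, CH2Cl2, −20 °C; aqueous citric acid), with the oxidant approaching anti to the isopropyl group, gives the α'-hydroxy enone F7. Acetylation (Ac2O, pyridine, DMAP) gives 15.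

**Further compounds**

F1 | step 3 | (2E,4E)-6-methylhepta-2,4-dien-1-yl acrylate | C=CC(=O)OC/C=C/C=C/C(C)C
F2 | step 3 | racemic cis-fused lactone, (3aR*,6S*,7aS*)-6-(propan-2-yl)-3a,6,7,7a-tetrahydro-2-benzofuran-1(3H)-one (racemate of 7) | O=C1OCC2C=CC(C(C)C)CC12
F3 | step 3 | (1S,2R,5S)-2-(hydroxymethyl)-N-[(1S)-1-phenylethyl]-5-(propan-2-yl)cyclohex-3-ene-1-carboxamide | OC[C@@H]1C=C[C@H](C(C)C)C[C@@H]1C(=O)N[C@@H](C)c1ccccc1
F4 | step 8 | [(3R,4S)-3-(4-nitrobenzoyloxy)-6-oxo-4-(propan-2-yl)cyclohex-1-en-1-yl]methyl 4-nitrobenzoate | O=C(OCC1=C[C@H](OC(=O)c2ccc(cc2)[N+](=O)[O-])[C@H](C(C)C)CC1=O)c1ccc(cc1)[N+](=O)[O-]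
F5 | step 8 | (4R,5S)-4-hydroxy-2-(hydroxymethyl)-5-(propan-2-yl)cyclohex-2-en-1-one (4-OH cis to isopropyl) | OCC1=C[C@H](O)[C@H](C(C)C)CC1=O
F6 | step 9 | trimethylsilyl dienol ether of 14 (C1–O–SiMe3, C1=C6, C2=C3; tiglates and C4, C5 configuration as in 14) | C/C=C(\C)C(=O)OCC1=C[C@H](OC(=O)/C(C)=C/C)[C@H](C(C)C)C=C1O[Si](C)(C)C
F7 | step 9 | 6-hydroxy analogue of 15 (C6–OH trans to isopropyl, otherwise as 15) | C/C=C(\C)C(=O)OCC1=C[C@H](OC(=O)/C(C)=C/C)[C@H](C(C)C)[C@@H](O)C1=O
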